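# Proposed total synthesis of garcinisidone C (33) by chromium carbene benzannulation of an aryl ethynyl ether

## Analysis of the target

Garcinisidone C (33) is a depsidone. A benzoyl ring A and a phenolic ring B are joined by a diaryl ether oxygen and by an ester, which close the seven-membered dibenzo[b,e][1,4]dioxepin-11-one ring C. Each benzene ring is fused to a 2,2-dimethyl-2H-pyran (ring D on A, ring E on B).

Ring A is hexasubstituted. Going round it: a1 prenyl, a2 pyran oxygen, a3 pyran carbon, a4 hydroxyl (hydrogen-bonded to the lactone carbonyl), a5 carbonyl carbon, a6 ether oxygen. Ring B is pentasubstituted: b1 ether oxygen, b2 hydrogen, b3 hydroxyl, b4 pyran oxygen, b5 pyran carbon, b6 ester oxygen.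

There is no stereocentre, so the problem is regiochemical: seven aryl–oxygen bonds and four aryl–carbon bonds must be placed without ambiguity. The sensitive groups are:

- the aryl ester of ring C, which is labile to base and nucleophiles;
- the two chromene double bonds and the prenyl group, which are labile to acid, electrophiles and hydride-abstracting oxidants;
- ring B itself, a hydroquinone derivative (b3–O and b6–O are para) that oxidises easily once b6–O is free.

The hardest bond is the diaryl ether, flanked on ring A by the prenyl group and the carboxyl carbon and on ring B by the ester oxygen. The strategy rests on ring B: b6–O lies para to b3–O, with the oxygen-bearing b1 and the unsubstituted b2 on one flank and the pyran atoms b4/b5 on the other. This is the 4-alkoxyphenol that an alkenyl(alkoxy)carbene, a terminal alkyne and a carbonyl ligand assemble.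

## Retrosynthetic reasoning

**33 ⇒ 31 (through 32).** The last operations only unmask functionality. The a4 hydroxyl is freed from its methoxymethyl ether, and the ring E double bond is formed by eliminating a methoxy group at the benzylic pyran carbon. The alkene is carried as this methoxy group because a late dehydrogenation of a plain chroman would not be selective. The prenyl CH2 on ring A (benzylic, allylic, flanked by two ring oxygens) gives up hydride far more easily than the ring E benzylic CH2, which has no para oxygen. An acid-triggered elimination leaves the prenyl group alone.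

**31 ⇒ 30.** The b3 hydroxyl is masked as a 2-(trimethylsilyl)ethyl ether. This oxygen substituent is the alkoxy group of the carbene, so it must be a group that comes from a primary alcohol (24) and leaves without hydrogenolysis or strong Lewis acid.

**30 ⇒ 29 ⇒ 28.** The lactone C(=O)–O bond of ring C is cut. It is the most labile skeletal bond and is best made after the diaryl ether, which then holds the b6 phenol next to the carboxyl group. Direct closure of the methyl ester 28 by its own phenoxide would trade a methyl ester for an aryl ester and is uphill. The ester is therefore first dealkylated to the acid 29, which is closed by dehydrative activation.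

**28 ⇒ 13 + 26 (key disconnection).** Ring B is taken apart into three pieces:

- b1 and b2 come from the alkyne carbons of the aryl ethynyl ether 13;
- b6 comes from a carbonyl ligand of 26;
- b3 is the carbene carbon of 26, and b4/b5 are the enol ether carbons of its dihydropyran.

The bonds cut are b6–b1, b2–b3 and b5–b6. The diaryl ether is never made by C–O coupling between two crowded arenes, because its oxygen is already on the alkyne. The forward reaction must insert the alkyne with the aryloxy carbon next to the CO-derived carbon, and must carry on through CO insertion and electrocyclisation.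

**26 ⇒ 23 + 24; 23 ⇒ 19 + 20.** The carbene carbon and its metal come from chromium hexacarbonyl (20) and the vinyllithium of the enol ether 19. The alkoxy group is introduced from alcohol 24 by exchange at an acyloxycarbene. Ether 19 goes back through allylic alcohol 18 to dihydropyranone 17, which is assembled from 14 and 15 by aldol addition and cyclisation.

**13 ⇒ 11 ⇒ 9 + 10.** The ethynyl ether is made from phenol 9 through the dichlorovinyl ether 11, using trichloroethylene (10) as the two-carbon unit.

**9 ⇒ 7 (through 8).** Both carbon substituents of ring A are delivered from oxygen by sigmatropic shifts. The prenyl group comes from a 1,1-dimethylallyl ether and ring D from a 1,1-dimethylpropargyl ether. Each migrating group has only one open ortho position at the moment it moves, so no regiochemical choice is left to the substrate. The phenol released by the first shift is the one that later becomes the ynol ether.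

**7 ⇒ 4 + 6; 4 ⇒ 3 ⇒ 1 + 2.** The three hydroxyls of 1 are told apart by their intrinsic differences. The para hydroxyl is the most acidic and takes the propargyl group from 2. The two ortho hydroxyls are equivalent: one is capped as the MOM ether, and the other, now chelated, carries the allyl group from carbonate 6, which is made from alcohol 5.

## Alternatives that were turned down

**Alternative 1: both pyran rings by a double propargyl Claisen cascade.**

- Disconnection: in each pyran, the aryl–C bond and the O–CMe2 bond are cut, leading back to the bis(2-methylbut-3-yn-2-yl) ether A2 of a prenylated depsidone.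
- Forward key step: heating A2 should trigger, on each ring, a [3,3] shift, a 1,5-hydrogen shift and an oxa-6π closure, giving the mono-MOM ether A1 of the natural product.
- For it: the reaction type is well known, the chromene oxidation level arrives directly, and both rings D and E form in one operation. On these points it is stronger than the chosen route, which needs an elimination step and an untested key reaction.
- Against it: all the difficulty is moved into A2. This is a depsidone with six differentiated aryl oxygens and a hindered diaryl ether, and the cascade does nothing to build it. In ring A the allene intermediate also sits between the new hydroxyl and the chelated a4 hydroxyl, so closure through the wrong oxygen is possible. A free phenol and an aryl lactone must survive prolonged heating.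
- Comparison: the chosen strategy offers a construction of ring B together with its ether link, which Alternative 1 leaves open.

**Alternative 2: oxidation of a depside catechol and intramolecular oxa-Michael closure.**

- Disconnection: the diaryl ether C–O bond at b1 is cut, leading back to the depside A4, an aryl ester whose ring B is a prenylated catechol.
- Forward key step: a mild oxidant converts the catechol into the ortho-quinone. The a6 phenol adds to the quinone carbon next to the ester oxygen, and tautomerisation gives depsidone A3.
- For it: it is short, biomimetic, needs no organometallic reagent, and ring size dictates where the phenol adds. In step count it is stronger than the chosen route.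
- Against it: the ortho-quinone carries a prenyl CH2 on the adjacent carbon and can tautomerise to a quinone methide before the hindered, hydrogen-bonded phenol attacks. The product catechol A3 is more easily oxidised than A4. Ring E is still missing and must be closed by a quinone oxidant that has to spare the ring A prenyl group.
- Comparison: the chosen route fixes the ring B oxygen pattern and the pyran in one bond-forming event, without handling ring B at the quinone oxidation level.

**Alternative 3: aryne aryloxy-carboxylation.**

- Disconnection: the diaryl ether C–O bond at a6 and the a5–carboxyl bond are cut, leading back to the ring A silyl triflate A6, the ring B phenol A7 and carbon dioxide (A8).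
- Forward key step: fluoride releases the aryne from A6. The phenoxide of A7 adds at the aryne carbon remote from the MOM ether, and the aryl anion is trapped by A8 to give acid A5.
- For it: it is fully convergent, the alkoxy group next to the aryne controls the regiochemistry, and the carboxyl group arrives as the free acid ready for lactonisation. On these points it is as strong as or stronger than the chosen route.
- Against it: the aryne carbon that must accept the phenoxide is next to the prenyl-bearing carbon, so an intramolecular ene reaction with the prenyl alkene is a built-in competitor. The aryl anion must also take up A8 faster than a proton. A6 is a hexasubstituted arene with adjacent silyl and triflate groups, and A7 needs its own multi-step synthesis with three differentiated oxygens. Three MOM ethers must then be handled around the lactonisation.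
- Comparison: the chosen route generates no high-energy intermediate beside the prenyl group and builds ring B instead of requiring it.

Key step: step 13

## Remarks on the chemistry

- The methoxy-bearing carbon created in step 9 is carried as a racemate. It becomes an sp2 carbon in step 17, so no stereocontrol is needed.
- Phenoxide, alkoxide and enolate salts formed by simple deprotonation and consumed in the same operation are not numbered separately.

## Route

Step 1
Reactants: 1 methyl 2,4,6-trihydroxybenzoate; 2 3-chloro-3-methylbut-1-yne
Product: 3 methyl 2,6-dihydroxy-4-[(2-methylbut-3-yn-2-yl)oxy]benzoate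
Conditions: 2 (1.05 equiv), DBU (1.1 equiv), CuCl2·2H2O (1 mol %), MeCN, 0 °C
Reagents that add atoms: none
Why: Copper-catalysed propargylic etherification of a phenol with a tertiary propargylic chloride. The hydroxyl para to the ester is the only one not hydrogen-bonded to the carbonyl and is the most acidic, so it is the one alkylated.

Step 2
Reactants: 3 methyl 2,6-dihydroxy-4-[(2-methylbut-3-yn-2-yl)oxy]benzoate
Product: 4 methyl 2-hydroxy-6-(methoxymethoxy)-4-[(2-methylbut-3-yn-2-yl)oxy]benzoate
Conditions: MOMCl (1.05 equiv), i-Pr2NEt, CH2Cl2, 0 °C
Reagents that add atoms: chloromethyl methyl ether, COCCl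
Why: Williamson-type O-alkylation. The two hydroxyls are equivalent, and after the first is capped the second is locked in a strong hydrogen bond to the ester carbonyl, which should stop the reaction at the monoether.

Step 3
Reactants: 5 2-methylbut-3-en-2-ol
Product: 6 tert-butyl (2-methylbut-3-en-2-yl) carbonate
Conditions: n-BuLi, THF, 0 °C; Boc2O, 0 °C to rt
Reagents that add atoms: di-tert-butyl dicarbonate, CC(C)(C)OC(=O)OC(=O)OC(C)(C)C
Why: O-Acylation of a tertiary lithium alkoxide with a dicarbonate gives the tertiary allylic carbonate used as the allyl donor in step 4.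

Step 4
Reactants: 4 methyl 2-hydroxy-6-(methoxymethoxy)-4-[(2-methylbut-3-yn-2-yl)oxy]benzoate; 6 tert-butyl (2-methylbut-3-en-2-yl) carbonate
Product: 7 methyl 2-(methoxymethoxy)-6-[(2-methylbut-3-en-2-yl)oxy]-4-[(2-methylbut-3-yn-2-yl)oxy]benzoate
Conditions: Pd(PPh3)4 (3 mol %), 6 (1.5 equiv), THF, 0 °C to rt
Reagents that add atoms: none
Why: Tsuji–Trost O-allylation. Zerovalent palladium ionises the carbonate to a 1,1-dimethylallyl palladium cation, CO2 and tert-butoxide, which deprotonates the phenol. Under kinetic control at low temperature the phenoxide attacks the more substituted allyl terminus and gives the tertiary ether.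

Step 5
Reactants: 7 methyl 2-(methoxymethoxy)-6-[(2-methylbut-3-en-2-yl)oxy]-4-[(2-methylbut-3-yn-2-yl)oxy]benzoate
Product: 9 methyl 7-hydroxy-5-(methoxymethoxy)-2,2-dimethyl-8-(3-methylbut-2-en-1-yl)-2H-chromene-6-carboxylate, via prenyl phenol 8 (not isolated)
Conditions: Eu(fod)3 (5 mol %), xylenes, 50 °C; then 140 °C
Reagents that add atoms: none
Why: Two aromatic Claisen rearrangements in sequence. The lanthanide-catalysed [3,3] shift of the dimethylallyl ether runs first and can only reach the one free position ortho to its oxygen, which installs the prenyl group and frees the phenol (8). At the higher temperature the propargyl ether can only move to the last aromatic C–H, and the allenyl phenol closes through the regenerated para oxygen (the other neighbour is a MOM ether) by 1,5-hydrogen shift and oxa-6π electrocyclisation.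

Step 6
Reactants: 9 methyl 7-hydroxy-5-(methoxymethoxy)-2,2-dimethyl-8-(3-methylbut-2-en-1-yl)-2H-chromene-6-carboxylate; 10 trichloroethylene
Product: 11 methyl 7-{[(E)-1,2-dichloroethenyl]oxy}-5-(methoxymethoxy)-2,2-dimethyl-8-(3-methylbut-2-en-1-yl)-2H-chromene-6-carboxylate
Conditions: 10 (1.5 equiv), K2CO3, DMF, 70 °C
Reagents that add atoms: none
Why: Base converts trichloroethylene into dichloroacetylene, and anti addition of the phenoxide gives the (E)-1,2-dichlorovinyl ether. The small, linear electrophile should tolerate the two ortho substituents of the phenol.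

Step 7
Reactants: 11 methyl 7-{[(E)-1,2-dichloroethenyl]oxy}-5-(methoxymethoxy)-2,2-dimethyl-8-(3-methylbut-2-en-1-yl)-2H-chromene-6-carboxylate
Product: 13 methyl 7-(ethynyloxy)-5-(methoxymethoxy)-2,2-dimethyl-8-(3-methylbut-2-en-1-yl)-2H-chromene-6-carboxylate, via lithium acetylide 12 (not isolated)
Conditions: n-BuLi (2.2 equiv), THF, −78 to −60 °C; MeOH, −78 °C
Reagents that add atoms: none
Why: Vinylic deprotonation and β-elimination give the chloroalkynyl ether, chlorine–lithium exchange gives the lithium alkynyl ether 12, and methanol protonates it. Both organolithium events are fast at −78 °C, whereas addition to the ester, which is flanked by two ortho oxygen substituents, should be slow.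

Step 8
Reactants: 14 (E)-4-methoxybut-3-en-2-one; 15 acetone
Product: 17 2,2-dimethyl-2,3-dihydro-4H-pyran-4-one, via aldol adduct 16 (not isolated)
Conditions: LiHMDS, THF, −78 °C; 15; AcOH; then TFA (cat.), CH2Cl2, rt
Reagents that add atoms: none
Why: The kinetic lithium enolate of the vinylogous ester adds to acetone (aldol addition). Acid then promotes intramolecular conjugate addition of the tertiary hydroxyl and loss of methanol, closing the dihydropyranone.

Step 9
Reactants: 17 2,2-dimethyl-2,3-dihydro-4H-pyran-4-one
Product: 18 racemic 2,2-dimethyl-3,4-dihydro-2H-pyran-4-ol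
Conditions: NaBH4, CeCl3·7H2O, MeOH, −40 °C
Reagents that add atoms: none
Why: Luche 1,2-reduction of the enone leaves the enol ether double bond in place. The carbinol centre is formed as a racemate, which is sufficient because it is removed in step 17.

Step 10
Reactants: 18 racemic 2,2-dimethyl-3,4-dihydro-2H-pyran-4-ol
Product: 19 racemic 4-methoxy-2,2-dimethyl-3,4-dihydro-2H-pyran
Conditions: NaH, MeI, THF, 0 °C to rt
Reagents that add atoms: iodomethane, CI
Why: Williamson methylation under basic conditions, which the acid-sensitive enol ether tolerates. The methyl ether is inert to the organolithium and chromium chemistry that follows and serves as the latent alkene of ring E.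

Step 11
Reactants: 19 racemic 4-methoxy-2,2-dimethyl-3,4-dihydro-2H-pyran; 20 chromium hexacarbonyl
Product: 23 tetramethylammonium pentacarbonyl[(4-methoxy-6,6-dimethyl-5,6-dihydro-4H-pyran-2-yl)carbonyl]chromate, via vinyllithium 21 (not isolated), via lithium acyl chromate 22 (not isolated)
Conditions: t-BuLi, THF/pentane, −78 to 0 °C; Cr(CO)6, Et2O, 0 °C to rt; Me4NBr, H2O
Reagents that add atoms: tetramethylammonium bromide, C[N+](C)(C)C.[Br-]
Why: The cyclic enol ether is lithiated at the vinylic carbon next to oxygen, as glycals are. The vinyllithium adds to a carbonyl ligand of Cr(CO)6 (Fischer route to acyl metalates), and cation exchange gives a salt that can be isolated and dried.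

Step 12
Reactants: 23 tetramethylammonium pentacarbonyl[(4-methoxy-6,6-dimethyl-5,6-dihydro-4H-pyran-2-yl)carbonyl]chromate; 24 2-(trimethylsilyl)ethanol
Product: 26 racemic pentacarbonyl{(4-methoxy-6,6-dimethyl-5,6-dihydro-4H-pyran-2-yl)[2-(trimethylsilyl)ethoxy]methylidene}chromium, via acetoxycarbene 25 (not isolated)
Conditions: AcBr, CH2Cl2, −40 °C; then 24, −40 °C to rt
Reagents that add atoms: none
Why: O-Acetylation of the acyl chromate gives a strongly electrophilic acyloxycarbene, which exchanges acetate for the primary alcohol by addition–elimination. This is the usual way to place an alkoxy group other than methoxy or ethoxy on a Fischer carbene.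

Step 13
Reactants: 13 methyl 7-(ethynyloxy)-5-(methoxymethoxy)-2,2-dimethyl-8-(3-methylbut-2-en-1-yl)-2H-chromene-6-carboxylate; 26 racemic pentacarbonyl{(4-methoxy-6,6-dimethyl-5,6-dihydro-4H-pyran-2-yl)[2-(trimethylsilyl)ethoxy]methylidene}chromium
Product: 28 racemic methyl 7-({5-hydroxy-4-methoxy-2,2-dimethyl-8-[2-(trimethylsilyl)ethoxy]-3,4-dihydro-2H-chromen-6-yl}oxy)-5-(methoxymethoxy)-2,2-dimethyl-8-(3-methylbut-2-en-1-yl)-2H-chromene-6-carboxylate, via tricarbonylchromium arene complex 27 (not isolated)
Conditions: 26 (1.5 equiv), THF (0.05 M), 50 °C, Ar; then air, MeCN, rt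
Reagents that add atoms: none
Why: Proposed new method: aryl ethynyl ethers have not been used as the alkyne in a Dötz benzannulation; the closest known reaction type is the benzannulation of dihydropyranyl (glycal-type) alkoxycarbene chromium complexes with ordinary terminal alkynes, which gives 8-alkoxychroman-5-ols. Thermal loss of one CO from the zerovalent chromium carbene 26 opens a site for the alkyne, and insertion into the Cr=C bond joins the terminal CH of 13 to the carbene carbon and leaves the aryloxy-bearing carbon on chromium as a vinylcarbene. CO insertion at that carbon gives a chromium-bound dienylketene, and ring B closes by 6π-electrocyclisation between the ketene carbon and C3 of the dihydropyran, followed by enolisation to the phenol, which forms as its Cr(CO)3 complex 27 and is released by air. Three C–C bonds are made (carbene carbon to alkyne CH, oxygen-bearing alkyne carbon to CO, CO to pyran C3), the pyran arrives already fused with its racemic methoxy-bearing carbon untouched, and no new stereocentre is created. The regiochemistry required is that shown by terminal alkynes in general (substituted end next to the CO-derived carbon), and here it is reinforced because the nucleophilic terminal carbon of the ynol ether attacks the electrophilic carbene carbon. The open question is whether the aryloxy-substituted vinylcarbene takes up CO or rests as a heteroatom-stabilised carbene, as ynamine adducts do; the aryloxy oxygen is a weak donor because its lone pair is shared with ring A and its ortho ester, which should keep the carbene electrophilic enough for CO insertion. THF and a moderate temperature favour the phenol over furan or cyclobutenone products for alkenyl carbenes, and the excess of 26 guards against incorporation of two alkynes.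

Step 14
Reactants: 28 racemic methyl 7-({5-hydroxy-4-methoxy-2,2-dimethyl-8-[2-(trimethylsilyl)ethoxy]-3,4-dihydro-2H-chromen-6-yl}oxy)-5-(methoxymethoxy)-2,2-dimethyl-8-(3-methylbut-2-en-1-yl)-2H-chromene-6-carboxylate
Product: 29 racemic 7-({5-hydroxy-4-methoxy-2,2-dimethyl-8-[2-(trimethylsilyl)ethoxy]-3,4-dihydro-2H-chromen-6-yl}oxy)-5-(methoxymethoxy)-2,2-dimethyl-8-(3-methylbut-2-en-1-yl)-2H-chromene-6-carboxylic acid
Conditions: n-PrSLi (excess), HMPA, rt, Ar; cold dilute aq. HCl to pH 4
Reagents that add atoms: none
Why: SN2 dealkylation of the ester at its methyl carbon by thiolate. This bypasses the carbonyl carbon, which the two ortho substituents shield from hydroxide, and leaves the MOM, silylethyl and alkyl methyl ethers untouched.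

Step 15
Reactants: 29 racemic 7-({5-hydroxy-4-methoxy-2,2-dimethyl-8-[2-(trimethylsilyl)ethoxy]-3,4-dihydro-2H-chromen-6-yl}oxy)-5-(methoxymethoxy)-2,2-dimethyl-8-(3-methylbut-2-en-1-yl)-2H-chromene-6-carboxylic acid
Product: 30 racemic protected depsidone (ring C lactone closed; ring A with MOM ether at a4, prenyl at a1 and ring D; ring B with 2-(trimethylsilyl)ethyl ether at b3 and a 4-methoxy-2,2-dimethylchroman at b4/b5)
Conditions: EDCI·HCl, DMAP, CH2Cl2 (2 mM), rt
Reagents that add atoms: none
Why: Carbodiimide (Steglich-type) lactonisation. The diaryl ether holds the b6 phenol within reach of the activated acid, so the seven-membered dioxepinone closes, and high dilution suppresses intermolecular esters.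

Step 16
Reactants: 30 racemic protected depsidone
Product: 31 racemic depsidone with free b3 hydroxyl (MOM ether at a4 and 4-methoxychroman retained)
Conditions: CsF, DMF, 80 °C; aq. NH4Cl
Reagents that add atoms: none
Why: Fluoride attacks silicon and triggers β-elimination of ethylene and Me3SiF, releasing the phenoxide. Anhydrous fluoride is chosen to avoid hydroxide, and the lactone carbonyl is shielded by its two ortho substituents.

Step 17
Reactants: 31 racemic depsidone with free b3 hydroxyl
Product: 33 garcinisidone C, via methoxychroman diphenol 32 (not isolated)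
Conditions: HCl (0.5 M), MeOH/THF, rt; concentrate; then pTsOH·H2O (10 mol %), toluene, 80 °C
Reagents that add atoms: none
Why: Acetal exchange removes the MOM group from the carbonyl-flanked phenol, with methanol trapping the formaldehyde equivalent. In the non-nucleophilic solvent the benzylic methyl ether then ionises (the cation is stabilised by the ortho pyran oxygen) and loses a proton (E1 elimination) to give the conjugated ring E alkene. Neither prenyl nor chromene has a free ortho hydroxyl to cyclise onto.

## Compound list

1 | methyl 2,4,6-trihydroxybenzoate | COC(=O)c1c(O)cc(O)cc1O | starting material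
2 | 3-chloro-3-methylbut-1-yne | CC(C)(Cl)C#C | starting material
3 | methyl 2,6-dihydroxy-4-[(2-methylbut-3-yn-2-yl)oxy]benzoate | COC(=O)c1c(O)cc(OC(C)(C)C#C)cc1O | intermediate
4 | methyl 2-hydroxy-6-(methoxymethoxy)-4-[(2-methylbut-3-yn-2-yl)oxy]benzoate | COC(=O)c1c(O)cc(OC(C)(C)C#C)cc1OCOC | intermediate
5 | 2-methylbut-3-en-2-ol | CC(C)(O)C=C | starting material
6 | tert-butyl (2-methylbut-3-en-2-yl) carbonate | CC(C)(C)OC(=O)OC(C)(C)C=C | intermediate
7 | methyl 2-(methoxymethoxy)-6-[(2-methylbut-3-en-2-yl)oxy]-4-[(2-methylbut-3-yn-2-yl)oxy]benzoate | COC(=O)c1c(OCOC)cc(OC(C)(C)C#C)cc1OC(C)(C)C=C | intermediate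
8 | methyl 2-hydroxy-6-(methoxymethoxy)-3-(3-methylbut-2-en-1-yl)-4-[(2-methylbut-3-yn-2-yl)oxy]benzoate | COC(=O)c1c(O)c(CC=C(C)C)c(OC(C)(C)C#C)cc1OCOC | intermediate (not isolated)
9 | methyl 7-hydroxy-5-(methoxymethoxy)-2,2-dimethyl-8-(3-methylbut-2-en-1-yl)-2H-chromene-6-carboxylate | CC(C)=CCc1c2c(C=CC(C)(C)O2)c(OCOC)c(C(=O)OC)c1O | intermediate
10 | trichloroethylene | ClC=C(Cl)Cl | starting material
11 | methyl 7-{[(E)-1,2-dichloroethenyl]oxy}-5-(methoxymethoxy)-2,2-dimethyl-8-(3-methylbut-2-en-1-yl)-2H-chromene-6-carboxylate | CC(C)=CCc1c2c(C=CC(C)(C)O2)c(OCOC)c(C(=O)OC)c1O/C(Cl)=C\Cl | intermediate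
12 | lithium acetylide of 13 | CC(C)=CCc1c2c(C=CC(C)(C)O2)c(OCOC)c(C(=O)OC)c1OC#C[Li] | intermediate (not isolated)
13 | methyl 7-(ethynyloxy)-5-(methoxymethoxy)-2,2-dimethyl-8-(3-methylbut-2-en-1-yl)-2H-chromene-6-carboxylate | CC(C)=CCc1c2c(C=CC(C)(C)O2)c(OCOC)c(C(=O)OC)c1OC#C | intermediate
14 | (E)-4-methoxybut-3-en-2-one | CO/C=C/C(C)=O | starting material
15 | acetone | CC(C)=O | starting material
16 | (E)-5-hydroxy-1-methoxy-5-methylhex-1-en-3-one | CO/C=C/C(=O)CC(C)(C)O | intermediate (not isolated)
17 | 2,2-dimethyl-2,3-dihydro-4H-pyran-4-one | CC1(C)CC(=O)C=CO1 | intermediate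
18 | racemic 2,2-dimethyl-3,4-dihydro-2H-pyran-4-ol | CC1(C)CC(O)C=CO1 | intermediate
19 | racemic 4-methoxy-2,2-dimethyl-3,4-dihydro-2H-pyran | COC1C=COC(C)(C)C1 | intermediate
20 | chromium hexacarbonyl, Cr(CO)6 | [Cr].[C-]#[O+].[C-]#[O+].[C-]#[O+].[C-]#[O+].[C-]#[O+].[C-]#[O+] | starting material
21 | racemic 6-lithio-4-methoxy-2,2-dimethyl-3,4-dihydro-2H-pyran | [Li]C1=CC(OC)CC(C)(C)O1 | intermediate (not isolated)
22 | lithium pentacarbonyl[(4-methoxy-6,6-dimethyl-5,6-dihydro-4H-pyran-2-yl)carbonyl]chromate | [Li+].[O-]C(=[Cr])C1=CC(OC)CC(C)(C)O1.[C-]#[O+].[C-]#[O+].[C-]#[O+].[C-]#[O+].[C-]#[O+] | intermediate (not isolated)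
23 | tetramethylammonium pentacarbonyl[(4-methoxy-6,6-dimethyl-5,6-dihydro-4H-pyran-2-yl)carbonyl]chromate | C[N+](C)(C)C.[O-]C(=[Cr])C1=CC(OC)CC(C)(C)O1.[C-]#[O+].[C-]#[O+].[C-]#[O+].[C-]#[O+].[C-]#[O+] | intermediate
24 | 2-(trimethylsilyl)ethanol | C[Si](C)(C)CCO | starting material
25 | pentacarbonyl[acetoxy(4-methoxy-6,6-dimethyl-5,6-dihydro-4H-pyran-2-yl)methylidene]chromium | CC(=O)OC(=[Cr])C1=CC(OC)CC(C)(C)O1.[C-]#[O+].[C-]#[O+].[C-]#[O+].[C-]#[O+].[C-]#[O+] | intermediate (not isolated)
26 | racemic pentacarbonyl{(4-methoxy-6,6-dimethyl-5,6-dihydro-4H-pyran-2-yl)[2-(trimethylsilyl)ethoxy]methylidene}chromium | C[Si](C)(C)CCOC(=[Cr])C1=CC(OC)CC(C)(C)O1.[C-]#[O+].[C-]#[O+].[C-]#[O+].[C-]#[O+].[C-]#[O+] | intermediate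
27 | tricarbonylchromium complex of 28 (metal on ring B) | CC(C)=CCc1c2c(C=CC(C)(C)O2)c(OCOC)c(C(=O)OC)c1Oc1cc(OCC[Si](C)(C)C)c2OC(C)(C)CC(OC)c2c1O.[Cr].[C-]#[O+].[C-]#[O+].[C-]#[O+] | intermediate (not isolated)
28 | racemic methyl 7-({5-hydroxy-4-methoxy-2,2-dimethyl-8-[2-(trimethylsilyl)ethoxy]-3,4-dihydro-2H-chromen-6-yl}oxy)-5-(methoxymethoxy)-2,2-dimethyl-8-(3-methylbut-2-en-1-yl)-2H-chromene-6-carboxylate | CC(C)=CCc1c2c(C=CC(C)(C)O2)c(OCOC)c(C(=O)OC)c1Oc1cc(OCC[Si](C)(C)C)c2OC(C)(C)CC(OC)c2c1O | intermediate
29 | racemic carboxylic acid corresponding to ester 28 | CC(C)=CCc1c2c(C=CC(C)(C)O2)c(OCOC)c(C(=O)O)c1Oc1cc(OCC[Si](C)(C)C)c2OC(C)(C)CC(OC)c2c1O | intermediate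
30 | racemic protected depsidone (a4 MOM ether, b3 2-(trimethylsilyl)ethyl ether, 4-methoxychroman on ring B) | CC(C)=CCc1c2c(c(OCOC)c3c1Oc1cc(OCC[Si](C)(C)C)c4c(c1OC3=O)C(OC)CC(C)(C)O4)C=CC(C)(C)O2 | intermediate
31 | racemic depsidone with free b3 hydroxyl (a4 MOM ether, 4-methoxychroman on ring B) | CC(C)=CCc1c2c(c(OCOC)c3c1Oc1cc(O)c4c(c1OC3=O)C(OC)CC(C)(C)O4)C=CC(C)(C)O2 | intermediate
32 | racemic 3,4-dihydro-4-methoxy derivative of garcinisidone C (both hydroxyls free) | CC(C)=CCc1c2c(c(O)c3c1Oc1cc(O)c4c(c1OC3=O)C(OC)CC(C)(C)O4)C=CC(C)(C)O2 | intermediate (not isolated)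
33 | garcinisidone C | CC(C)=CCc1c2c(c(O)c3c1Oc1cc(O)c4c(c1OC3=O)C=CC(C)(C)O4)C=CC(C)(C)O2 | target

## Step count and least certain steps

Total step count: 17. Longest linear sequence: 11 steps (1 → 3 → 4 → 7 → 9 → 11 → 13 → 28 → 29 → 30 → 31 → 33, steps 1, 2, 4, 5, 6, 7, 13, 14, 15, 16, 17).

**Step 13 (key step, new method).**
- What may go wrong: the sequence may stop after alkyne insertion, because the aryloxy-substituted vinylcarbene is heteroatom-stabilised and may not take up CO. It may also divert to cyclobutenone, furan or two-alkyne products, or the ynol ether may oligomerise on the Lewis-acidic metal.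
- Fallback by known chemistry, setting out from carbene 26 and phenol 9 and returning at 28:
  - Carbene 26 is benzannulated with commercial 2-ethynyl-4,4,5,5-tetramethyl-1,3,2-dioxaborolane (alkynylboronates are established partners, and the boryl group is expected next to the new hydroxyl). This gives the boronate 4-methoxy-2,2-dimethyl-6-(4,4,5,5-tetramethyl-1,3,2-dioxaborolan-2-yl)-8-[2-(trimethylsilyl)ethoxy]chroman-5-ol F1.
  - Acetylation (Ac2O, pyridine) gives its acetate F2.
  - Chan–Lam etherification of phenol 9 with F2 (Cu(OAc)2, pyridine, boric acid, molecular sieves, air) gives the O-acetate of 28, F3.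
  - Methanolysis (K2CO3, MeOH) returns 28.
- The weak point of the fallback is the coupling of two hindered partners, which is the reason it is not the main route.

**Step 7.**
- What may go wrong: butyllithium may add to the ester carbonyl in competition with vinylic deprotonation and chlorine–lithium exchange.
- Fallback, setting out from 11 and returning at 13:
  - The ester of 11 is dealkylated with KOSiMe3 in THF to the acid 7-{[(E)-1,2-dichloroethenyl]oxy}-5-(methoxymethoxy)-2,2-dimethyl-8-(3-methylbut-2-en-1-yl)-2H-chromene-6-carboxylic acid F4.
  - F4 is treated with n-BuLi (3.3 equiv, −78 °C), so that the carboxylate protects the carbonyl carbon during elimination and exchange.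
  - The acetylide is protonated with one equivalent of MeOH to give the lithium carboxylate of the ethynyl ether F5. This is not acidified, because a free ortho acid could add to the ynol ether.
  - F5 is methylated in the same flask with MeI in DMF to give 13.

**Step 4 (and the ordering in step 5).**
- What may go wrong: O-allylation of the chelated phenol may be sluggish, the tertiary ether may re-ionise and isomerise to the linear prenyl ether, or the propargyl ether may rearrange before the allyl ether.
- Fallback, setting out from 1 and returning at 8 (which then enters the 140 °C stage of step 5):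
  - Direct C-prenylation of 1 with 1-bromo-3-methylbut-2-ene and DBU (unambiguous by symmetry, though expected to be inefficient) gives methyl 2,4,6-trihydroxy-3-(3-methylbut-2-en-1-yl)benzoate F6.
  - Copper-catalysed propargylation of its para hydroxyl with 2 gives methyl 2,6-dihydroxy-3-(3-methylbut-2-en-1-yl)-4-[(2-methylbut-3-yn-2-yl)oxy]benzoate F7.
  - Mono-MOM protection of the less hindered chelated hydroxyl (the one not flanked by the prenyl group) gives 8.

**Step 17.**
- What may go wrong: acid may cause methanolysis of the aryl lactone during MOM removal, or cationic side reactions at the prenyl or chromene groups during the elimination.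
- Fallback, setting out from 28 and returning at 33: the acid steps are run before the lactone exists, where methanolysis of the methyl ester is degenerate.
  - 28 is treated with HCl/MeOH and then pTsOH/toluene to give the chromene ester F9 (free a4 and b6 hydroxyls, silylethyl ether retained).
  - Thiolate dealkylation gives the acid F10.
  - Carbodiimide lactonisation gives the silylethyl ether of garcinisidone C, F11.
  - CsF in DMF gives 33.

**Step 16.**
- What may go wrong: the lactone may be opened by the phenoxide released or by adventitious hydroxide at 80 °C.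
- Fallback, setting out from 29 and returning at 31: the silylethyl ether is cleaved at the seco-acid stage with CsF in DMF under argon. This gives the hydroquinone acid F8, which is lactonised at once under high dilution with EDCI/DMAP. Only the hydroxyl ortho to the diaryl ether can reach the acid, so 31 results.

## Further compounds

F1 | step 13 | racemic 4-methoxy-2,2-dimethyl-6-(4,4,5,5-tetramethyl-1,3,2-dioxaborolan-2-yl)-8-[2-(trimethylsilyl)ethoxy]chroman-5-ol | COC1CC(C)(C)Oc2c(OCC[Si](C)(C)C)cc(B3OC(C)(C)C(C)(C)O3)c(O)c12
F2 | step 13 | acetate of F1 | COC1CC(C)(C)Oc2c(OCC[Si](C)(C)C)cc(B3OC(C)(C)C(C)(C)O3)c(OC(C)=O)c12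
F3 | step 13 | O-acetate of 28 | CC(C)=CCc1c2c(C=CC(C)(C)O2)c(OCOC)c(C(=O)OC)c1Oc1cc(OCC[Si](C)(C)C)c2OC(C)(C)CC(OC)c2c1OC(C)=O
F4 | step 7 | 7-{[(E)-1,2-dichloroethenyl]oxy}-5-(methoxymethoxy)-2,2-dimethyl-8-(3-methylbut-2-en-1-yl)-2H-chromene-6-carboxylic acid | CC(C)=CCc1c2c(C=CC(C)(C)O2)c(OCOC)c(C(=O)O)c1O/C(Cl)=C\Cl
F5 | step 7 | lithium 7-(ethynyloxy)-5-(methoxymethoxy)-2,2-dimethyl-8-(3-methylbut-2-en-1-yl)-2H-chromene-6-carboxylate | [Li+].CC(C)=CCc1c2c(C=CC(C)(C)O2)c(OCOC)c(C(=O)[O-])c1OC#C
F6 | step 4 | methyl 2,4,6-trihydroxy-3-(3-methylbut-2-en-1-yl)benzoate | COC(=O)c1c(O)cc(O)c(CC=C(C)C)c1O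
F7 | step 4 | methyl 2,6-dihydroxy-3-(3-methylbut-2-en-1-yl)-4-[(2-methylbut-3-yn-2-yl)oxy]benzoate | COC(=O)c1c(O)cc(OC(C)(C)C#C)c(CC=C(C)C)c1O
F8 | step 16 | racemic hydroquinone acid (29 without its silylethyl group) | CC(C)=CCc1c2c(C=CC(C)(C)O2)c(OCOC)c(C(=O)O)c1Oc1cc(O)c2OC(C)(C)CC(OC)c2c1O
F9 | step 17 | methyl 5-hydroxy-7-({5-hydroxy-2,2-dimethyl-8-[2-(trimethylsilyl)ethoxy]-2H-chromen-6-yl}oxy)-2,2-dimethyl-8-(3-methylbut-2-en-1-yl)-2H-chromene-6-carboxylate | CC(C)=CCc1c2c(C=CC(C)(C)O2)c(O)c(C(=O)OC)c1Oc1cc(OCC[Si](C)(C)C)c2OC(C)(C)C=Cc2c1O
F10 | step 17 | carboxylic acid corresponding to F9 | CC(C)=CCc1c2c(C=CC(C)(C)O2)c(O)c(C(=O)O)c1Oc1cc(OCC[Si](C)(C)C)c2OC(C)(C)C=Cc2c1O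
F11 | step 17 | garcinisidone C 2-(trimethylsilyl)ethyl ether at the ring B hydroxyl | CC(C)=CCc1c2c(c(O)c3c1Oc1cc(OCC[Si](C)(C)C)c4c(c1OC3=O)C=CC(C)(C)O4)C=CC(C)(C)O2
A1 | alternative 1 | garcinisidone C methoxymethyl ether at the ring B hydroxyl | CC(C)=CCc1c2c(c(O)c3c1Oc1cc(OCOC)c4c(c1OC3=O)C=CC(C)(C)O4)C=CC(C)(C)O2
A2 | alternative 1 | prenylated depsidone bis(2-methylbut-3-yn-2-yl) ether | CC(C)=CCc1c(OC(C)(C)C#C)cc(O)c2c1Oc1cc(OCOC)c(OC(C)(C)C#C)cc1OC2=O
A3 | alternative 2 | depsidone with ring B catechol and ring B prenyl group | CC(C)=CCc1c2c(c(OCOC)c3c1Oc1cc(O)c(O)c(CC=C(C)C)c1OC3=O)C=CC(C)(C)O2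
A4 | alternative 2 | depside: 3,4-dihydroxy-2-(3-methylbut-2-en-1-yl)phenyl ester of the ring A hydroxy acid | CC(C)=CCc1c2c(C=CC(C)(C)O2)c(OCOC)c(C(=O)Oc2ccc(O)c(O)c2CC=C(C)C)c1O
A5 | alternative 3 | 7-{[5,8-bis(methoxymethoxy)-2,2-dimethyl-2H-chromen-6-yl]oxy}-5-(methoxymethoxy)-2,2-dimethyl-8-(3-methylbut-2-en-1-yl)-2H-chromene-6-carboxylic acid | CC(C)=CCc1c2c(C=CC(C)(C)O2)c(OCOC)c(C(=O)O)c1Oc1cc(OCOC)c2OC(C)(C)C=Cc2c1OCOC
A6 | alternative 3 | 5-(methoxymethoxy)-2,2-dimethyl-8-(3-methylbut-2-en-1-yl)-6-(trimethylsilyl)-2H-chromen-7-yl trifluoromethanesulfonate | CC(C)=CCc1c2c(C=CC(C)(C)O2)c(OCOC)c([Si](C)(C)C)c1OS(=O)(=O)C(F)(F)F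
A7 | alternative 3 | 5,8-bis(methoxymethoxy)-2,2-dimethyl-2H-chromen-6-ol | Oc1cc(OCOC)c2OC(C)(C)C=Cc2c1OCOC
A8 | alternative 3 | carbon dioxide | O=C=O
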